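**Assumptions.** Cembrane numbering is used throughout: C1 is the ring CH bearing the acrylate (C15=C17, C16=O), C3 is the carbinol, C11 bears OAc and C12 bears the lactone oxygen. The SMILES is read as (1R,3S,4E,7E,11S,12R). Numbered compounds are substrates, fragment partners and products; simple reagents are given by name and SMILES in each step. The route is a paper design and has not been run.

## Retrosynthetic overview

1. The 7‑membered α‑methylene lactone is formed last (second ring) by transannular opening of an (11S,12S)‑epoxide at C12 by the C16 acid, with inversion, which gives 11S‑OH/12R‑O directly.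
2. The acrylic acid comes from a malonate (decarboxylative Mannich methylenation); the 3S carbinol comes from CBS reduction of the macrocyclic enone.
3. The 14‑membered carbocycle is formed first, by intramolecular Nozaki–Hiyama–Kishi coupling (C3–C4) of an aldehyde and an E‑vinyl iodide.
4. C1 and the malonate come from an organocatalytic Michael addition to an enal made by cross‑metathesis; C13–C14 comes from an epoxy triflate plus allyl cuprate; the epoxide comes from Sharpless epoxidation.
5. The C4–C13 chain comes from geranyl bromide and propynyl Grignard, then hydrozirconation–iodination and SeO2 oxidation.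

## Forward route

**Step 1**
Reactants: 1 geranyl bromide; 2 1‑propynylmagnesium bromide
Product: 3 (5E)‑6,10‑dimethylundeca‑5,9‑dien‑2‑yne
Conditions: CuI (5 mol %), THF, 0 °C → rt
Reagents that add atoms: 1‑propynylmagnesium bromide, CC#C[Mg]Br
Why: Cu(I)‑catalysed SN2 alkynylation of a primary allylic bromide gives the skipped enyne with the E‑olefin (future C7=C8) untouched.

**Step 2**
Reactants: 3
Product: 4 (2E,5E)‑2‑iodo‑6,10‑dimethylundeca‑2,5,9‑triene
Conditions: Cp2Zr(H)Cl (2 equiv), THF, 50 °C; then I2, 0 °C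
Reagents that add atoms: iodine, II
Why: Schwartz hydrozirconation is syn and, after equilibration, places Zr on the methyl‑bearing alkyne carbon; iodinolysis with retention gives the E‑vinyl iodide (future C4=C5).

**Step 3**
Reactants: 4
Product: 5 (2E,6E,9E)‑10‑iodo‑2,6‑dimethylundeca‑2,6,9‑trien‑1‑ol
Conditions: SeO2 (0.3 equiv), t‑BuOOH, salicylic acid (cat.), CH2Cl2, rt; then NaBH4, MeOH, 0 °C
Reagents that add atoms: tert‑butyl hydroperoxide, CC(C)(C)OO (via selenium dioxide, O=[Se]=O)
Why: Sharpless–Riley allylic oxidation (ene/[2,3]) selectively hydroxylates the E‑methyl of the terminal trisubstituted olefin, giving the E‑allylic alcohol (C13‑OH).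

**Step 4**
Reactants: 5
Product: 6 [(2S,3S)‑3‑[(3E,6E)‑7‑iodo‑3‑methylocta‑3,6‑dien‑1‑yl]‑2‑methyloxiran‑2‑yl]methanol
Conditions: Ti(OiPr)4 (10 mol %), L‑(+)‑DET (12 mol %), t‑BuOOH, 4 Å MS, CH2Cl2, −20 °C
Reagents that add atoms: tert‑butyl hydroperoxide, CC(C)(C)OO
Why: Sharpless asymmetric epoxidation is directed only to the allylic‑alcohol olefin; L‑(+)‑tartrate gives the (2S,3S) epoxide from this E‑alcohol, which is (11S,12S) in cembrane numbering.

**Step 5**
Reactants: 6
Product: 7 the primary triflate of 6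
Conditions: Tf2O, 2,6‑lutidine, CH2Cl2, −78 °C (used crude)
Reagents that add atoms: triflic anhydride, O=S(=O)(OS(=O)(=O)C(F)(F)F)C(F)(F)F
Why: O‑sulfonylation activates C13 without touching either stereocentre.

**Step 6**
Reactants: 7; 8 allylmagnesium bromide
Product: 9 (2S,3S)‑2‑(but‑3‑en‑1‑yl)‑3‑[(3E,6E)‑7‑iodo‑3‑methylocta‑3,6‑dien‑1‑yl]‑2‑methyloxirane
Conditions: CuBr·SMe2 (20 mol %), Et2O, −78 → −40 °C
Reagents that add atoms: allylmagnesium bromide, C=CC[Mg]Br
Why: Cu‑catalysed sp3–sp3 coupling of a primary triflate (Kotsuki type) is faster than opening of the hindered trisubstituted epoxide and forms C13–C14.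

**Step 7**
Reactants: 9; 10 (E)‑crotonaldehyde
Product: 11 (2E)‑5‑[(2S,3S)‑3‑[(3E,6E)‑7‑iodo‑3‑methylocta‑3,6‑dien‑1‑yl]‑2‑methyloxiran‑2‑yl]pent‑2‑enal
Conditions: Hoveyda–Grubbs II (5 mol %), crotonaldehyde (5 equiv), CH2Cl2, 40 °C
Reagents that add atoms: crotonaldehyde, C/C=C/C=O
Why: Olefin cross‑metathesis of the only monosubstituted alkene with an enal gives the E‑enal (C1=C2–C3HO); the trisubstituted olefins and vinyl iodide are inert.

**Step 8**
Reactants: 11; 12 dimethyl malonate
Product: 13 dimethyl 2‑[(3R)‑1‑oxo‑5‑[(2S,3S)‑3‑[(3E,6E)‑7‑iodo‑3‑methylocta‑3,6‑dien‑1‑yl]‑2‑methyloxiran‑2‑yl]pentan‑3‑yl]propanedioate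
Conditions: (S)‑α,α‑bis[3,5‑bis(trifluoromethyl)phenyl]prolinol TMS ether (10 mol %), EtOH, 0 °C
Reagents that add atoms: dimethyl malonate, COC(=O)CC(=O)OC
Why: Jørgensen–Hayashi iminium‑catalysed Michael addition; the (S)‑catalyst shields one face of the E,s‑trans iminium so malonate adds to give 1R (catalyst control).

**Step 9**
Reactants: 13
Product: 14 dimethyl 2‑[(1R,4E,7E,11S,12S)‑11,12‑epoxy‑3‑hydroxy‑4,8,12‑trimethylcyclotetradeca‑4,7‑dien‑1‑yl]propanedioate (C3 epimer mixture)
Conditions: CrCl2 (10 equiv), NiCl2 (0.1 equiv), DMSO/THF, rt, 2 mM, slow addition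
Reagents that add atoms: none
Why: Intramolecular Nozaki–Hiyama–Kishi coupling forms C3–C4 and the 14‑membered ring with retention of the E‑olefin; the C3 configuration is not relied on here because both epimers converge in Steps 10–11.

**Step 10**
Reactants: 14
Product: 15 the corresponding 3‑ketone (macrocyclic enone)
Conditions: Dess–Martin periodinane, NaHCO3, CH2Cl2, 0 °C
Reagents that add atoms: none
Why: Neutral oxidation of the allylic alcohol converges the epimers without isomerising the skipped diene.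

**Step 11**
Reactants: 15
Product: 16 dimethyl 2‑[(1R,3S,4E,7E,11S,12S)‑11,12‑epoxy‑3‑hydroxy‑4,8,12‑trimethylcyclotetradeca‑4,7‑dien‑1‑yl]propanedioate
Conditions: (R)‑Me‑CBS (1.2 equiv), catecholborane, toluene, −78 °C; silylate promptly
Reagents that add atoms: none
Why: Corey–Bakshi–Shibata reduction with the α‑methyl alkenyl group as the large substituent; the (R)‑catalyst gives the 3S allylic alcohol (reagent control).

**Step 12**
Reactants: 16
Product: 17 the 3‑O‑TBS ether of 16
Conditions: TBSCl, imidazole, DMF, rt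
Reagents that add atoms: TBSCl, CC(C)(C)[Si](C)(C)Cl
Why: Silylation stops the C3 hydroxyl from forming a δ‑lactone with the malonate or competing in the later epoxide opening.

**Step 13**
Reactants: 17
Product: 18 the malonic diacid of 17
Conditions: LiOH·H2O, THF/MeOH/H2O, 40 °C; then pH 4, 0 °C
Reagents that add atoms: lithium hydroxide, [Li+].[OH-]
Why: Saponification; the trisubstituted epoxide, TBS ether and skipped diene are base‑stable, and there is no carbonyl left that could trigger retro‑Michael loss of malonate.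

**Step 14**
Reactants: 18
Product: 19 2‑[(1R,3S,4E,7E,11S,12S)‑3‑(tert‑butyldimethylsilyloxy)‑11,12‑epoxy‑4,8,12‑trimethylcyclotetradeca‑4,7‑dien‑1‑yl]prop‑2‑enoic acid
Conditions: (CH2O)n, Et2NH, EtOAc, reflux
Reagents that add atoms: formaldehyde (paraformaldehyde), C=O
Why: Mannich reaction of the malonic acid followed by decarboxylative elimination gives the 2‑substituted acrylic acid (C15=C17) under near‑neutral conditions; C1 is untouched.

**Step 15**
Reactants: 19
Product: 20 11‑O‑deacetyl‑3‑O‑TBS derivative of the target (7‑membered lactone closed; 11S‑OH, 12R)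
Conditions: CSA (10 mol %), CH2Cl2 (2 mM), 0 °C → rt
Reagents that add atoms: none
Why: Acid‑promoted transannular 7‑exo opening of the epoxide by the carboxylic acid at the tertiary carbon (Markovnikov) with inversion turns 12S into 12R and leaves 11S as the free alcohol.

**Step 16**
Reactants: 20
Product: 21 3‑O‑TBS derivative of the target
Conditions: Ac2O, pyridine, DMAP (cat.), CH2Cl2, rt
Reagents that add atoms: acetic anhydride, CC(=O)OC(C)=O
Why: Acylation of the only free (secondary) hydroxyl, with retention at C11.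

**Step 17**
Reactants: 21
Product: 22 target
Conditions: HF·pyridine, pyridine/THF, 0 °C → rt
Reagents that add atoms: none
Why: Mildly acidic desilylation reveals the 3S alcohol without acetate migration or lactone opening.

## Compound list

1 | geranyl bromide, (2E)‑1‑bromo‑3,7‑dimethylocta‑2,6‑diene | CC(C)=CCC/C(C)=C/CBr | starting material
2 | 1‑propynylmagnesium bromide | CC#C[Mg]Br | starting material
3 | (5E)‑6,10‑dimethylundeca‑5,9‑dien‑2‑yne | CC(C)=CCC/C(C)=C/CC#CC | intermediate
4 | (2E,5E)‑2‑iodo‑6,10‑dimethylundeca‑2,5,9‑triene | CC(C)=CCC/C(C)=C/C/C=C(\C)I | intermediate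
5 | (2E,6E,9E)‑10‑iodo‑2,6‑dimethylundeca‑2,6,9‑trien‑1‑ol | OC/C(C)=C/CC/C(C)=C/C/C=C(\C)I | intermediate
6 | [(2S,3S)‑3‑[(3E,6E)‑7‑iodo‑3‑methylocta‑3,6‑dien‑1‑yl]‑2‑methyloxiran‑2‑yl]methanol | OC[C@]1(C)O[C@H]1CC/C(C)=C/C/C=C(\C)I | intermediate
7 | triflate of 6 | O=S(=O)(OC[C@]1(C)O[C@H]1CC/C(C)=C/C/C=C(\C)I)C(F)(F)F | intermediate
8 | allylmagnesium bromide | C=CC[Mg]Br | starting material
9 | (2S,3S)‑2‑(but‑3‑en‑1‑yl)‑3‑[(3E,6E)‑7‑iodo‑3‑methylocta‑3,6‑dien‑1‑yl]‑2‑methyloxirane | C=CCC[C@]1(C)O[C@H]1CC/C(C)=C/C/C=C(\C)I | intermediate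
10 | (E)‑crotonaldehyde | C/C=C/C=O | starting material
11 | (2E)‑5‑[(2S,3S)‑3‑[(3E,6E)‑7‑iodo‑3‑methylocta‑3,6‑dien‑1‑yl]‑2‑methyloxiran‑2‑yl]pent‑2‑enal | O=C/C=C/CC[C@]1(C)O[C@H]1CC/C(C)=C/C/C=C(\C)I | intermediate
12 | dimethyl malonate | COC(=O)CC(=O)OC | starting material
13 | dimethyl 2‑[(3R)‑1‑oxo‑5‑(epoxy‑dienyl iodide chain)pentan‑3‑yl]malonate (full name in Step 8) | COC(=O)C(C(=O)OC)[C@@H](CC=O)CC[C@]1(C)O[C@H]1CC/C(C)=C/C/C=C(\C)I | intermediate
14 | dimethyl 2‑[(1R,4E,7E,11S,12S)‑11,12‑epoxy‑3‑hydroxy‑4,8,12‑trimethylcyclotetradeca‑4,7‑dien‑1‑yl]malonate, C3 epimers | COC(=O)C(C(=O)OC)[C@H]1CC(O)/C(C)=C/C/C=C(\C)CC[C@@H]2O[C@@]2(C)CC1 | intermediate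
15 | 3‑oxo analogue of 14 (macrocyclic enone) | COC(=O)C(C(=O)OC)[C@H]1CC(=O)/C(C)=C/C/C=C(\C)CC[C@@H]2O[C@@]2(C)CC1 | intermediate
16 | (1R,3S,11S,12S)‑alcohol | COC(=O)C(C(=O)OC)[C@H]1C[C@H](O)/C(C)=C/C/C=C(\C)CC[C@@H]2O[C@@]2(C)CC1 | intermediate
17 | 3‑O‑TBS ether of 16 | COC(=O)C(C(=O)OC)[C@H]1C[C@H](O[Si](C)(C)C(C)(C)C)/C(C)=C/C/C=C(\C)CC[C@@H]2O[C@@]2(C)CC1 | intermediate
18 | malonic diacid of 17 | OC(=O)C(C(=O)O)[C@H]1C[C@H](O[Si](C)(C)C(C)(C)C)/C(C)=C/C/C=C(\C)CC[C@@H]2O[C@@]2(C)CC1 | intermediate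
19 | 2‑[(1R,3S,4E,7E,11S,12S)‑3‑TBSO‑11,12‑epoxy‑4,8,12‑trimethylcyclotetradeca‑4,7‑dien‑1‑yl]acrylic acid | OC(=O)C(=C)[C@H]1C[C@H](O[Si](C)(C)C(C)(C)C)/C(C)=C/C/C=C(\C)CC[C@@H]2O[C@@]2(C)CC1 | intermediate
20 | 11‑O‑deacetyl‑3‑O‑TBS derivative of the target (1R,3S,11S,12R) | C=C1C(=O)O[C@]2(C)CC[C@@H]1C[C@H](O[Si](C)(C)C(C)(C)C)/C(C)=C/C/C=C(\C)CC[C@@H]2O | intermediate
21 | 3‑O‑TBS derivative of the target | C=C1C(=O)O[C@]2(C)CC[C@@H]1C[C@H](O[Si](C)(C)C(C)(C)C)/C(C)=C/C/C=C(\C)CC[C@@H]2OC(C)=O | intermediate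
22 | target (1R,3S,4E,7E,11S,12R) | C=C1C(=O)O[C@]2(C)CC[C@@H]1C[C@H](O)/C(C)=C/C/C=C(\C)CC[C@@H]2OC(C)=O | target

## Summary

Total steps: 17. Longest linear sequence: 17 (fully linear from geranyl bromide).

Steps most likely to fail, each with a fallback that changes the approach:

1. **Step 15, transannular acid opening of the epoxide to the 7‑membered lactone.** The C12 cation‑like centre could instead be captured by the C7=C8 olefin or undergo a Meinwald shift. Fallback: form the C12–O bond by acylation instead. Hydrolyse the epoxide of 17 with aqueous HClO4 (same inversion at C12, giving the 11S,12R diol), protect O11 as PMB, and after Steps 13–14 close the lactone by acylating the tertiary C12 alkoxide (2‑pyridyl thioester/AgOTf or MNBA); then exchange PMB for acetate.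
2. **Step 9, NHK macrocyclisation of a flexible seco‑aldehyde bearing a malonate.** Oligomerisation, protonation of the alkenyl‑chromium, or lactonisation of the chromium alkoxide onto the malonate are the risks. Fallback: omit Step 2, carry the C4≡C5 alkyne, and close the ring by Ni(0)/NHC‑catalysed reductive alkyne–aldehyde macrocyclisation with Et3SiH, which gives the E‑trisubstituted allylic silyl ether directly.
3. **Step 6, SN2 at the neopentyl‑type epoxy triflate.** Displacement may be slow relative to epoxide opening. Fallback: switch to the Payne‑isomeric electrophile. Hydrolyse 6 to the 11S,12R triol, tosylate the primary hydroxyl and close to the unhindered 12,13‑epoxide, then open at C13 with allylMgBr/CuI; the resulting 11,12‑diol is carried forward with the acylative lactone closure of fallback 1.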